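**Retrosynthetic overview**

1. Rings A and B are bought as benzene rings. Ring A comes from phloracetophenone 1, masked as its dibenzyl ether 2. Ring B comes from protocatechualdehyde 3, sulfated at O-4 first to give 4, so the sulfate is in place before any ring is built.
2. Key disconnection: the O1–C2 and C3–O bonds of ring C, the only ring formed and formed last. This opens ring C to chalcone 5 by way of trans-dihydroflavonol 6; the chalcone C=C comes from an aldol condensation of 2 with 4 in the same flask.
3. Flavonol 7 gives target 8 by loss of the two benzyl groups on ring A.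

Assumption: the target has no stereocentre and is achiral, so no enantiomer has to be chosen; the sulfate is carried as its potassium salt and protonated in the last operation to the hydrogen sulfate that the SMILES shows.

**Route**

Step 1
Reactants: 1 2',4',6'-trihydroxyacetophenone
Product: 2 1-[2,4-bis(benzyloxy)-6-hydroxyphenyl]ethan-1-one
Conditions: BnBr (2.05 equiv), K2CO3 (2.1 equiv), DMF, rt, 16 h
Reagents that add atoms: benzyl bromide, BrCc1ccccc1
Why: Williamson ether synthesis; the 4-OH and one ortho OH are alkylated, while the last ortho OH is held in a hydrogen bond to the acetyl C=O and stays free under carbonate at room temperature; no stereocentre.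

Step 2
Reactants: 3 3,4-dihydroxybenzaldehyde
Product: 4 potassium 4-formyl-2-hydroxyphenyl sulfate
Conditions: KOH (1.0 equiv), MeOH, 0 °C, then strip; Me3N·SO3 (1.1 equiv), DMF, 40 °C, 6 h
Reagents that add atoms: sulfur trioxide–trimethylamine complex, C[N+](C)(C)S(=O)(=O)[O-]; potassium hydroxide, [K+].[OH-]
Why: Sulfation of a phenoxide by a sulfur trioxide–amine complex; with exactly one equivalent of KOH only the 4-OH (para to CHO, pKa about 7, against about 11 for the 3-OH) is ionised, so SO3 goes to O-4, the same bias that gives 4-O-alkylation of this aldehyde with one equivalent of mild base; no stereocentre.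

Step 3
Reactants: 2 1-[2,4-bis(benzyloxy)-6-hydroxyphenyl]ethan-1-one, 4 potassium 4-formyl-2-hydroxyphenyl sulfate
Product: 7 potassium 5,7-di-O-benzylquercetin 4'-O-sulfate, via chalcone sulfate 5 (not isolated), via trans-dihydroflavonol sulfate 6 (not isolated)
Conditions: 4 (1.15 equiv), KOH (50% aq, 8 equiv), EtOH–1,4-dioxane (1:1), rt, 40 h; then MeOH, 30% H2O2 (6 equiv), 0 °C to rt, 8 h
Reagents that add atoms: hydrogen peroxide, OO
Why: Proposed new method: a one-pot Claisen–Schmidt condensation and Algar–Flynn–Oyamada oxidative oxa-cyclisation run on an unprotected aryl sulfate monoester, a substrate class on which this chemistry has not been shown, with the sulfate acting as its own protecting group; the ArOSO3− group is inert to HO− and HOO− (its S–O bond needs acid to cleave) and, being para and nearly electronically neutral, leaves the enone of 5 electrophilic, so the 2'-phenoxide closes 6-endo on the β-carbon (O1–C2 bond) while HOO− delivers oxygen to the α-carbon (C3–O bond) to give racemic trans-6 (both centres set by anti addition across the E-alkene and then erased), which excess alkaline H2O2 dehydrogenates to the flavonol; the closest known reaction is the Algar–Flynn–Oyamada flavonol synthesis, also run one-pot from acetophenone and aldehyde, on ether-protected polyphenols.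

Step 4
Reactants: 7 potassium 5,7-di-O-benzylquercetin 4'-O-sulfate
Product: 8 quercetin 4'-O-sulfate (hydrogen sulfate form)
Conditions: H2 (1 atm), 10% Pd/C, MeOH–THF–H2O, rt, 3 h; filter; HCl (1.0 equiv, aq), 0 °C; C18 (H2O to MeOH), lyophilise
Reagents that add atoms: none
Why: Catalytic hydrogenolysis of the two benzyl aryl ethers; the aryl sulfate monoester and the flavonol C2=C3 bond are not reduced at 1 atm and room temperature, and one equivalent of cold HCl turns the potassium salt into the hydrogen sulfate as drawn; no stereocentre.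

**Compound list**

1 | 2',4',6'-trihydroxyacetophenone (phloracetophenone) | CC(=O)c1c(O)cc(O)cc1O | starting material
2 | 1-[2,4-bis(benzyloxy)-6-hydroxyphenyl]ethan-1-one | CC(=O)c1c(O)cc(OCc2ccccc2)cc1OCc1ccccc1 | intermediate
3 | 3,4-dihydroxybenzaldehyde (protocatechualdehyde) | O=Cc1ccc(O)c(O)c1 | starting material
4 | potassium 4-formyl-2-hydroxyphenyl sulfate | [K+].O=Cc1ccc(OS(=O)(=O)[O-])c(O)c1 | intermediate
5 | potassium 4-[(E)-3-[2,4-bis(benzyloxy)-6-hydroxyphenyl]-3-oxoprop-1-en-1-yl]-2-hydroxyphenyl sulfate (chalcone sulfate) | [K+].O=C(/C=C/c1ccc(OS(=O)(=O)[O-])c(O)c1)c1c(O)cc(OCc2ccccc2)cc1OCc1ccccc1 | intermediate (not isolated)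
6 | potassium 4-[rac-(2R,3R)-5,7-bis(benzyloxy)-3-hydroxy-4-oxochroman-2-yl]-2-hydroxyphenyl sulfate (racemic trans-dihydroflavonol sulfate, one enantiomer drawn) | [K+].O=C1[C@H](O)[C@@H](c2ccc(OS(=O)(=O)[O-])c(O)c2)Oc2cc(OCc3ccccc3)cc(OCc3ccccc3)c12 | intermediate (not isolated)
7 | potassium 4-[5,7-bis(benzyloxy)-3-hydroxy-4-oxo-4H-chromen-2-yl]-2-hydroxyphenyl sulfate (potassium 5,7-di-O-benzylquercetin 4'-O-sulfate) | [K+].O=c1c(O)c(-c2ccc(OS(=O)(=O)[O-])c(O)c2)oc2cc(OCc3ccccc3)cc(OCc3ccccc3)c12 | intermediate
8 | 2-hydroxy-4-(3,5,7-trihydroxy-4-oxo-4H-chromen-2-yl)phenyl hydrogen sulfate (quercetin 4'-O-sulfate) | O=c1c(O)c(-c2ccc(OS(=O)(=O)O)c(O)c2)oc2cc(O)cc(O)c12 | target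

**Step count and risks**

Total steps: 4 (steps 1 and 2 run in parallel). Longest linear sequence: 3 (1 to 2 to 7 to 8, or 3 to 4 to 7 to 8).

Most likely to fail, step 3 (the proposed new step). The 6'-benzyloxy group can divert the oxidative cyclisation to the aurone by 5-exo attack at the α-carbon, the anionic aldehyde 4 may condense slowly, and the free 3-phenoxide may be degraded by alkaline peroxide. The fallback uses known chemistry only and puts the sulfate on after ring C is made. It sets out from 3 and comes back to the route at 8.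
- 3 is protected at its more acidic 4-OH (MOMCl, K2CO3, acetone) to give 3-hydroxy-4-(methoxymethoxy)benzaldehyde F1, then benzylated (BnBr, K2CO3, DMF) to 3-(benzyloxy)-4-(methoxymethoxy)benzaldehyde F2.
- Claisen–Schmidt condensation of F2 with 2 (KOH, EtOH) gives the isolated 2'-hydroxy-3,4',6'-tris(benzyloxy)-4-(methoxymethoxy)chalcone F3.
- Classical Algar–Flynn–Oyamada oxidation (H2O2, NaOH, MeOH–THF, 0 °C) takes F3 through racemic trans-5,7,3'-tri-O-benzyl-4'-O-(methoxymethyl)dihydroquercetin F4 (not isolated) to 5,7,3'-tri-O-benzyl-4'-O-(methoxymethyl)quercetin F5.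
- Benzylation of the 3-OH (BnBr, K2CO3, DMF) gives 3,5,7,3'-tetra-O-benzyl-4'-O-(methoxymethyl)quercetin F6, and HCl in MeOH–THF removes the MOM group to give 3,5,7,3'-tetra-O-benzylquercetin F7.
- The only free phenol of F7 is sulfated (KOH, then Me3N·SO3, DMF) to potassium 3,5,7,3'-tetra-O-benzylquercetin 4'-O-sulfate F8, and hydrogenolysis and protonation as in step 4 give 8.

Second, step 2. Some 3-O-sulfate or bis-sulfate may form, and the isomers are hard to separate as salts. The fallback fixes the regiochemistry with a blocking group instead of relying on pKa. It sets out from 3 and comes back at 4.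
- The dianion of 3 (NaH, 2.2 equiv, DMSO) is alkylated at its more nucleophilic 3-oxide with allyl bromide (1.0 equiv) to give 3-(allyloxy)-4-hydroxybenzaldehyde F9.
- Its single phenol is sulfated (KOH, then Me3N·SO3, DMF) to potassium 2-(allyloxy)-4-formylphenyl sulfate F10.
- Pd(PPh3)4 (zerovalent palladium, 2 mol %) with morpholine in THF–MeOH removes the allyl group to give 4.

Third, step 1. Mono-, tri- and C-benzylated products can lower the yield of 2 and complicate its purification. The fallback swaps selective protection for exhaustive protection and selective deprotection. It sets out from 1 and comes back at 2.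
- 1 is fully benzylated (BnBr, 3.5 equiv, K2CO3, DMF, 80 °C) to 1-[2,4,6-tris(benzyloxy)phenyl]ethan-1-one F11.
- MgBr2·OEt2 in toluene–Et2O at reflux removes only one benzyl group ortho to the carbonyl, through chelation, to give 2.

Further compounds
F1 | step 3 | 3-hydroxy-4-(methoxymethoxy)benzaldehyde | O=Cc1ccc(OCOC)c(O)c1
F2 | step 3 | 3-(benzyloxy)-4-(methoxymethoxy)benzaldehyde | O=Cc1ccc(OCOC)c(OCc2ccccc2)c1
F3 | step 3 | 2'-hydroxy-3,4',6'-tris(benzyloxy)-4-(methoxymethoxy)chalcone, (E) | O=C(/C=C/c1ccc(OCOC)c(OCc2ccccc2)c1)c1c(O)cc(OCc2ccccc2)cc1OCc1ccccc1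
F4 | step 3 | racemic trans-5,7,3'-tri-O-benzyl-4'-O-(methoxymethyl)dihydroquercetin, (2R,3R) enantiomer drawn | O=C1[C@H](O)[C@@H](c2ccc(OCOC)c(OCc3ccccc3)c2)Oc2cc(OCc3ccccc3)cc(OCc3ccccc3)c12
F5 | step 3 | 5,7,3'-tri-O-benzyl-4'-O-(methoxymethyl)quercetin | O=c1c(O)c(-c2ccc(OCOC)c(OCc3ccccc3)c2)oc2cc(OCc3ccccc3)cc(OCc3ccccc3)c12
F6 | step 3 | 3,5,7,3'-tetra-O-benzyl-4'-O-(methoxymethyl)quercetin | O=c1c(OCc2ccccc2)c(-c2ccc(OCOC)c(OCc3ccccc3)c2)oc2cc(OCc3ccccc3)cc(OCc3ccccc3)c12
F7 | step 3 | 3,5,7,3'-tetra-O-benzylquercetin | O=c1c(OCc2ccccc2)c(-c2ccc(O)c(OCc3ccccc3)c2)oc2cc(OCc3ccccc3)cc(OCc3ccccc3)c12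
F8 | step 3 | potassium 3,5,7,3'-tetra-O-benzylquercetin 4'-O-sulfate | [K+].O=c1c(OCc2ccccc2)c(-c2ccc(OS(=O)(=O)[O-])c(OCc3ccccc3)c2)oc2cc(OCc3ccccc3)cc(OCc3ccccc3)c12
F9 | step 2 | 3-(allyloxy)-4-hydroxybenzaldehyde | O=Cc1ccc(O)c(OCC=C)c1
F10 | step 2 | potassium 2-(allyloxy)-4-formylphenyl sulfate | [K+].O=Cc1ccc(OS(=O)(=O)[O-])c(OCC=C)c1
F11 | step 1 | 1-[2,4,6-tris(benzyloxy)phenyl]ethan-1-one | CC(=O)c1c(OCc2ccccc2)cc(OCc2ccccc2)cc1OCc1ccccc1
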